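Ring C (O1, C2, C3, C4, C4a, C8a) is traced back to the five-membered ring of a 2-aryl-2-(iodomethyl)benzofuran-3(2H)-one that lacks C3. In the key step a Dowd–Beckwith radical 1,2-acyl shift moves the C4 carbonyl from C2 to the exocyclic CH2 group, which inserts C3 and delivers the complete flavanone skeleton in one operation. The step exploits that C2 carries both O1 and ring B, so that the ring-expanded radical is benzylic and alpha-oxygenated. The precursor comes from a 7-alkylated coumaranone by alpha-arylation and iodomethylation. The Z side chain stems from carbomagnesiation of propargyl alcohol, and C2 is rendered (S) by transfer-hydrogenative kinetic resolution.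

Key step: step 11

Remark: flavanone numbering (rings A, B, C; O1, C2 to C8a) is used for the target and its chromanone precursors. The SMILES is read as 2S and as Z at the side-chain alkene (CH2OH cis to the benzylic CH2).

Step 1
Reactants: 1 propargyl alcohol
Product: 3 (Z)-3-iodo-2-methylprop-2-en-1-ol, via vinylmagnesium alkoxide 2 (not isolated)
Conditions: MeMgBr (2.5 equiv), CuI (10 mol %), Et2O, -10 °C to rt; then I2, THF, -20 °C
Reagents that add atoms: methylmagnesium bromide C[Mg]Br; iodine [I][I]
Why: Copper-catalysed anti-carbomagnesiation of the propargylic alkoxide places methyl on the inner carbon and magnesium on the terminus cis to CH2O through a five-membered chelate, and iodinolysis with retention fixes the Z geometry of the later side chain.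

Step 2
Reactants: 3 (Z)-3-iodo-2-methylprop-2-en-1-ol
Product: 4 tert-butyl{[(Z)-3-iodo-2-methylprop-2-en-1-yl]oxy}dimethylsilane
Conditions: TBSCl, imidazole, CH2Cl2, 0 °C to rt
Reagents that add atoms: tert-butyldimethylsilyl chloride C[Si](C)(Cl)C(C)(C)C
Why: Standard silyl ether protection of a primary alcohol, which leaves the vinyl iodide untouched.

Step 3
Reactants: 4 tert-butyl{[(Z)-3-iodo-2-methylprop-2-en-1-yl]oxy}dimethylsilane
Product: 6 (Z)-4-(tert-butyldimethylsilyloxy)-3-methylbut-2-en-1-ol, via vinyllithium 5 (not isolated)
Conditions: n-BuLi, Et2O, -78 °C; then paraformaldehyde, -78 °C to rt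
Reagents that add atoms: formaldehyde (as paraformaldehyde) C=O; n-butyllithium [Li]CCCC (lithium of 5 only)
Why: Iodine–lithium exchange of a vinyl iodide and hydroxymethylation of the vinyllithium both proceed with retention of the double-bond geometry.

Step 4
Reactants: 6 (Z)-4-(tert-butyldimethylsilyloxy)-3-methylbut-2-en-1-ol
Product: 7 {[(Z)-4-bromo-2-methylbut-2-en-1-yl]oxy}(tert-butyl)dimethylsilane
Conditions: CBr4, PPh3, CH2Cl2, 0 °C
Reagents that add atoms: carbon tetrabromide BrC(Br)(Br)Br
Why: The Appel bromination converts the primary allylic alcohol by SN2 displacement under neutral conditions, so neither allylic transposition nor Z/E isomerisation should occur and the TBS ether survives.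

Step 5
Reactants: 8 4-bromobenzene-1,2-diol
Product: 9 4-bromo-1,2-bis(methoxymethoxy)benzene
Conditions: MOMCl (2.5 equiv), i-Pr2NEt, CH2Cl2, 0 °C to rt
Reagents that add atoms: chloromethyl methyl ether COCCl
Why: MOM ether formation on both phenols gives an aryl bromide that is stable to base and to radicals.

Step 6
Reactants: 10 1-(2,6-dihydroxy-4-methoxyphenyl)ethanone; 7 {[(Z)-4-bromo-2-methylbut-2-en-1-yl]oxy}(tert-butyl)dimethylsilane
Product: 11 1-{2,6-dihydroxy-4-methoxy-3-[(2Z)-4-(tert-butyldimethylsilyloxy)-3-methylbut-2-en-1-yl]phenyl}ethanone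
Conditions: DBU (1.1 equiv), THF, 0 °C to rt
Reagents that add atoms: none
Why: C-Alkylation of an acylphloroglucinol-type phenoxide, in which the two free ring positions of 10 are equivalent, the ambident anion of this electron-rich ring takes soft allylic bromides at carbon, and SN2 attack at the primary carbon keeps the Z geometry.

Step 7
Reactants: 11 1-{2,6-dihydroxy-4-methoxy-3-[(2Z)-4-(tert-butyldimethylsilyloxy)-3-methylbut-2-en-1-yl]phenyl}ethanone
Product: 12 1-{2-hydroxy-4-methoxy-6-(methoxymethoxy)-3-[(2Z)-4-(tert-butyldimethylsilyloxy)-3-methylbut-2-en-1-yl]phenyl}ethanone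
Conditions: MOMCl (1.05 equiv), i-Pr2NEt, CH2Cl2, 0 °C
Reagents that add atoms: chloromethyl methyl ether COCCl
Why: Selective MOM protection, because the hydroxyl flanked by the side chain and the acetyl group is more hindered and more strongly chelated, so one equivalent of MOMCl should take the 6-OH and leave the phenol that becomes O1.

Step 8
Reactants: 12 1-{2-hydroxy-4-methoxy-6-(methoxymethoxy)-3-[(2Z)-4-(tert-butyldimethylsilyloxy)-3-methylbut-2-en-1-yl]phenyl}ethanone
Product: 15 6-methoxy-4-(methoxymethoxy)-7-[(2Z)-4-(tert-butyldimethylsilyloxy)-3-methylbut-2-en-1-yl]benzofuran-3(2H)-one, via bis-TMS enol ether 13 (not isolated), via bromoketone 14 (not isolated)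
Conditions: LiHMDS (2.3 equiv), TMSCl, THF, -78 °C; NBS (1.0 equiv), -78 °C; then K2CO3, MeOH, 0 °C to rt
Reagents that add atoms: chlorotrimethylsilane C[Si](C)(C)Cl (silyl groups of 13 and 14 only); N-bromosuccinimide O=C1CCC(=O)N1Br (bromine of 14 only)
Why: Regiospecific alpha-bromination of the ketone through its silyl enol ether, which should outcompete the trisubstituted alkene and the arene for NBS at low temperature, is followed by methanolysis of the aryl silyl ether and intramolecular Williamson etherification (5-exo-tet) to the benzofuranone.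

Step 9
Reactants: 15 6-methoxy-4-(methoxymethoxy)-7-[(2Z)-4-(tert-butyldimethylsilyloxy)-3-methylbut-2-en-1-yl]benzofuran-3(2H)-one; 9 4-bromo-1,2-bis(methoxymethoxy)benzene
Product: 16 rac-2-[3,4-bis(methoxymethoxy)phenyl]-6-methoxy-4-(methoxymethoxy)-7-[(2Z)-4-(tert-butyldimethylsilyloxy)-3-methylbut-2-en-1-yl]benzofuran-3(2H)-one
Conditions: Pd2(dba)3 (2.5 mol %), XPhos (6 mol %), K3PO4, toluene, 80 °C, argon
Reagents that add atoms: none
Why: In this palladium-catalysed ketone alpha-arylation (Buchwald–Hartwig–Miura type) the acidic O-CH2-C=O position is enolised by a mild base and the monoarylated product rests as its stabilised enolate, which disfavours a second arylation; C2 is formed racemic and is configurationally labile at this stage.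

Step 10
Reactants: 16 rac-2-[3,4-bis(methoxymethoxy)phenyl]-6-methoxy-4-(methoxymethoxy)-7-[(2Z)-4-(tert-butyldimethylsilyloxy)-3-methylbut-2-en-1-yl]benzofuran-3(2H)-one
Product: 17 rac-2-[3,4-bis(methoxymethoxy)phenyl]-2-(iodomethyl)-6-methoxy-4-(methoxymethoxy)-7-[(2Z)-4-(tert-butyldimethylsilyloxy)-3-methylbut-2-en-1-yl]benzofuran-3(2H)-one
Conditions: NaH, THF/DMPU, 0 °C; CH2I2 (8 equiv), 45 °C
Reagents that add atoms: diiodomethane ICI
Why: Enolate alkylation with excess diiodomethane is the standard entry to Dowd–Beckwith substrates; the soft electrophile should be taken at C2 to give the racemic quaternary centre and a beta-iodo ketone that has no alpha-hydrogen and so cannot eliminate.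

Step 11
Reactants: 17 rac-2-[3,4-bis(methoxymethoxy)phenyl]-2-(iodomethyl)-6-methoxy-4-(methoxymethoxy)-7-[(2Z)-4-(tert-butyldimethylsilyloxy)-3-methylbut-2-en-1-yl]benzofuran-3(2H)-one
Product: 18 rac-2-[3,4-bis(methoxymethoxy)phenyl]-7-methoxy-5-(methoxymethoxy)-8-[(2Z)-4-(tert-butyldimethylsilyloxy)-3-methylbut-2-en-1-yl]chroman-4-one
Conditions: Bu3SnH (1.2 equiv) and AIBN (0.2 equiv) by syringe pump, benzene (0.005 M), reflux
Reagents that add atoms: none
Why: Dowd–Beckwith ring expansion: the stannyl radical abstracts iodine from 17, the primary radical adds 3-exo-trig to the ketone carbon of the five-membered ring, and the cyclopropyloxy radical cleaves the old C2–C(=O) bond, so the exocyclic CH2 is inserted as C3 and the furanone ring becomes the six-membered ring C. The closest precedent is the one-carbon expansion of 2-(halomethyl)cyclopentanones and 2-(halomethyl)-1-indanones, in which an ester usually stabilises the product radical; here O1 and ring B take that role and make the C2 radical tertiary, benzylic and alpha-oxygenated, which should render the fragmentation irreversible. Ring C is the only ring formed, and it arises by a 1,2-acyl shift (3-exo closure, then beta-scission of the ring-fusion bond), not by direct cyclisation. The new stereocentre C2 is created by hydrogen transfer from Bu3SnH to a planar radical without a control element, so 18 is racemic and the configuration is secured in step 12. The step needs the acyl shift to outrun direct reduction of the primary radical, which slow addition and high dilution secure, and to outrun the neophyl-type 1,2-shift of ring B, which is secured because acyl groups are known to migrate much faster than aryl groups. The remote trisubstituted alkene, the MOM ethers and the TBS ether are inert to tin radicals.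

Step 12
Reactants: 18 rac-2-[3,4-bis(methoxymethoxy)phenyl]-7-methoxy-5-(methoxymethoxy)-8-[(2Z)-4-(tert-butyldimethylsilyloxy)-3-methylbut-2-en-1-yl]chroman-4-one
Product: 19 (2S)-2-[3,4-bis(methoxymethoxy)phenyl]-7-methoxy-5-(methoxymethoxy)-8-[(2Z)-4-(tert-butyldimethylsilyloxy)-3-methylbut-2-en-1-yl]chroman-4-one
Conditions: Cp*RhCl[(R,R)-TsDPEN] (1 mol %), HCO2H/Et3N 5:2, EtOAc, rt, stopped just past half conversion; chromatography
Reagents that add atoms: none
Why: In this kinetic resolution by Noyori–Ikariya asymmetric transfer hydrogenation, a method established for racemic flavanones, the (R,R)-catalyst delivers hydride to the carbonyl face that leads to the 4R carbinol, which lies anti to ring B only in the (2R)-enantiomer, so the (2R)-ketone should be consumed as the cis-flavan-4-ol while the (2S)-ketone 19 remains.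

Step 13
Reactants: 19 (2S)-2-[3,4-bis(methoxymethoxy)phenyl]-7-methoxy-5-(methoxymethoxy)-8-[(2Z)-4-(tert-butyldimethylsilyloxy)-3-methylbut-2-en-1-yl]chroman-4-one
Product: 20 (2S)-2-(3,4-dihydroxyphenyl)-5-hydroxy-8-[(2Z)-4-hydroxy-3-methylbut-2-en-1-yl]-7-methoxychroman-4-one (target)
Conditions: 3 M aq. HCl, MeOH/THF, 40 °C
Reagents that add atoms: none
Why: Acid-catalysed acetal and silyl ether solvolysis removes the three MOM groups and the TBS group in one operation, the acidic medium avoids the base-induced ring opening to the chalcone that racemises flavanones, and the side chain has no free ortho phenol to cyclise with and no cation-stabilising substituent at its primary allylic alcohol.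

Compound list
1 | propargyl alcohol | C#CCO | starting material
2 | (Z)-vinylmagnesium alkoxide from carbomagnesiation | Br[Mg]/C=C(/C)CO[Mg]Br | intermediate
3 | (Z)-3-iodo-2-methylprop-2-en-1-ol | I/C=C(/C)CO | intermediate
4 | tert-butyl{[(Z)-3-iodo-2-methylprop-2-en-1-yl]oxy}dimethylsilane | I/C=C(/C)CO[Si](C)(C)C(C)(C)C | intermediate
5 | (Z)-vinyllithium from 4 | [Li]/C=C(/C)CO[Si](C)(C)C(C)(C)C | intermediate
6 | (Z)-4-(tert-butyldimethylsilyloxy)-3-methylbut-2-en-1-ol | OC/C=C(/C)CO[Si](C)(C)C(C)(C)C | intermediate
7 | {[(Z)-4-bromo-2-methylbut-2-en-1-yl]oxy}(tert-butyl)dimethylsilane | BrC/C=C(/C)CO[Si](C)(C)C(C)(C)C | intermediate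
8 | 4-bromobenzene-1,2-diol | Oc1ccc(Br)cc1O | starting material
9 | 4-bromo-1,2-bis(methoxymethoxy)benzene | COCOc1ccc(Br)cc1OCOC | intermediate
10 | 1-(2,6-dihydroxy-4-methoxyphenyl)ethanone | CC(=O)c1c(O)cc(OC)cc1O | starting material
11 | 3-C-alkylated 2,6-dihydroxy-4-methoxyacetophenone, Z side chain | CC(=O)c1c(O)cc(OC)c(C/C=C(/C)CO[Si](C)(C)C(C)(C)C)c1O | intermediate
12 | 6-O-MOM ether of 11, free 2-OH next to the side chain | CC(=O)c1c(OCOC)cc(OC)c(C/C=C(/C)CO[Si](C)(C)C(C)(C)C)c1O | intermediate
13 | trimethylsilyl enol ether and aryl trimethylsilyl ether of 12 | C=C(O[Si](C)(C)C)c1c(OCOC)cc(OC)c(C/C=C(/C)CO[Si](C)(C)C(C)(C)C)c1O[Si](C)(C)C | intermediate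
14 | alpha-bromoketone, aryl trimethylsilyl ether | O=C(CBr)c1c(OCOC)cc(OC)c(C/C=C(/C)CO[Si](C)(C)C(C)(C)C)c1O[Si](C)(C)C | intermediate
15 | 6-methoxy-4-(methoxymethoxy)-7-[(2Z)-side chain]benzofuran-3(2H)-one | COc1cc(OCOC)c2c(c1C/C=C(/C)CO[Si](C)(C)C(C)(C)C)OCC2=O | intermediate
16 | racemic 2-[3,4-bis(methoxymethoxy)phenyl] derivative of 15 | COc1cc(OCOC)c2c(c1C/C=C(/C)CO[Si](C)(C)C(C)(C)C)OC(c1ccc(OCOC)c(OCOC)c1)C2=O | intermediate
17 | racemic 2-aryl-2-(iodomethyl)benzofuran-3(2H)-one | COc1cc(OCOC)c2c(c1C/C=C(/C)CO[Si](C)(C)C(C)(C)C)OC(CI)(c1ccc(OCOC)c(OCOC)c1)C2=O | intermediate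
18 | racemic protected flavanone | COc1cc(OCOC)c2c(c1C/C=C(/C)CO[Si](C)(C)C(C)(C)C)OC(c1ccc(OCOC)c(OCOC)c1)CC2=O | intermediate
19 | (2S)-protected flavanone | COc1cc(OCOC)c2c(c1C/C=C(/C)CO[Si](C)(C)C(C)(C)C)O[C@H](c1ccc(OCOC)c(OCOC)c1)CC2=O | intermediate
20 | (2S)-2-(3,4-dihydroxyphenyl)-5-hydroxy-8-[(2Z)-4-hydroxy-3-methylbut-2-en-1-yl]-7-methoxychroman-4-one | COc1cc(O)c2c(c1C/C=C(/C)CO)O[C@H](c1ccc(O)c(O)c1)CC2=O | target

Total step count: 13. Longest linear sequence: 12 (steps 1 to 4, then 6 to 13).

Steps most likely to fail

Step 11. Hydrogen transfer to the primary radical may occur before the 3-exo attack, because the carbonyl group is deactivated by two donor oxygens. A 1,6-hydrogen shift from the benzylic CH2 of the side chain may also divert the chain. The fallback separates bond formation from bond cleavage. It sets out from 17, which would be closed with SmI2 in THF at -78 °C (intramolecular Barbier reaction of a beta-iodo ketone) to the ring-fused cyclopropanol F1. This would then be opened oxidatively with Mn(pic)3 (manganese tris(pyridine-2-carboxylate)) in DMF in the presence of Bu3SnH. Cleavage of the ring-fusion bond gives the more stabilised beta-keto radical, which is the same C2 radical, and the sequence comes back to the route at 18.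

Step 10. The ambident 3-oxidobenzofuran enolate may be alkylated at oxygen, or the slow substitution at diiodomethane may allow two enolates to be bridged by one CH2 group. The fallback replaces alkylation by an aldol reaction. It sets out from 16, which with aqueous formaldehyde and catalytic benzyltrimethylammonium hydroxide in THF should give the C-hydroxymethylated ketone F2, since attack through oxygen is reversible and unproductive. An Appel-type iodination (I2, PPh3, imidazole, toluene, 60 °C) then comes back to the route at 17.

Step 12. The rate difference between the two enantiomers may be too small, because the 5-OMOM group slows hydride transfer to both. The fallback gives up partial conversion. It sets out from 18, which would be reduced completely by a Corey–Bakshi–Shibata reduction ((S)-Me-CBS oxazaborolidine, catecholborane, toluene, -78 °C). The reagent should set 4R in both enantiomers. This gives the trans-(2S,4R)-flavan-4-ol F3 and the cis-(2R,4R)-flavan-4-ol F4 as diastereomers that can be separated by chromatography. Oxidation of F3 with Dess–Martin periodinane comes back to the route at 19.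

Further compounds
F1 | step 11 | racemic 1a-aryl-6b-hydroxy-1,1a-dihydrocyclopropa[b]benzofuran (cis-fused cyclopropanol) | COc1cc(OCOC)c2c(c1C/C=C(/C)CO[Si](C)(C)C(C)(C)C)OC1(c3ccc(OCOC)c(OCOC)c3)CC21O
F2 | step 10 | racemic 2-aryl-2-(hydroxymethyl)benzofuran-3(2H)-one | COc1cc(OCOC)c2c(c1C/C=C(/C)CO[Si](C)(C)C(C)(C)C)OC(CO)(c1ccc(OCOC)c(OCOC)c1)C2=O
F3 | step 12 | trans-(2S,4R)-protected flavan-4-ol | COc1cc(OCOC)c2c(c1C/C=C(/C)CO[Si](C)(C)C(C)(C)C)O[C@H](c1ccc(OCOC)c(OCOC)c1)C[C@H]2O
F4 | step 12 | cis-(2R,4R)-protected flavan-4-ol | COc1cc(OCOC)c2c(c1C/C=C(/C)CO[Si](C)(C)C(C)(C)C)O[C@@H](c1ccc(OCOC)c(OCOC)c1)C[C@H]2O
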